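**Retrosynthetic overview**
1. Target 17 is a meso oxolane (O1, C2–C5) with 4-hydroxyphenyl rings (ring B) on C2 and C5 and 2,4-dihydroxybenzoyl groups (ring A) on C3 and C4. The plan rests on C2 and C5. Each is bonded to O1 and is para-benzylic to a free phenol, so each is the exocyclic carbon of a latent p-quinone methide.
2. O1–C2 and O1–C5 are cut together. O1 goes back to water, and the oxolane, the only ring built in the route, opens to the meso 1,4-diketone 13 with two 4-hydroxybenzyl groups and benzylated ring A.
3. C3–C4 is cut by oxidative enolate homocoupling to two molecules of dihydrochalcone 10.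
4. Compound 10 goes back through chalcone 9 to acetophenone 3 and aldehyde 5 (directed aldol addition, elimination, alkene hydrogenation).
5. Forward order: C3–C4 bond, ring B phenols freed, oxolane closed, four benzyl ethers removed.

Key step: step 7

Remark: the SMILES decodes to 2,3-trans, 3,4-cis, 4,5-trans, that is (2R,3R,4S,5S). This is a meso compound with a mirror plane through O1 and the midpoint of C3–C4, so only relative configuration has to be controlled.

**Step 1**
Reactants: 1 2',4'-dihydroxyacetophenone; 2 benzyl bromide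
Product: 3 2',4'-bis(benzyloxy)acetophenone
Conditions: BnBr (2.5 equiv), K2CO3, DMF, 80 °C
Reagents that add atoms: benzyl bromide 2, BrCc1ccccc1
Why: Williamson ether synthesis; the hydrogen-bonded 2'-OH is the slower site, so excess benzyl bromide and heating in DMF are used to drive both phenols to the ether, and no stereocentre is involved.

**Step 2**
Reactants: 4 4-hydroxybenzaldehyde
Product: 5 4-(tert-butyldimethylsilyloxy)benzaldehyde
Conditions: TBSCl, imidazole, CH2Cl2, rt
Reagents that add atoms: tert-butyldimethylsilyl chloride, CC(C)(C)[Si](C)(C)Cl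
Why: Imidazole-promoted silylation of a phenol gives a ring B protecting group that is orthogonal to benzyl and can later be removed by buffered fluoride without base.

**Step 3**
Reactants: 3 2',4'-bis(benzyloxy)acetophenone; 5 4-(tert-butyldimethylsilyloxy)benzaldehyde
Product: 9 (E)-1-[2,4-bis(benzyloxy)phenyl]-3-[4-(tert-butyldimethylsilyloxy)phenyl]prop-2-en-1-one, via lithium enolate 6 (not isolated), via lithium aldolate 7 (not isolated), via aldol mesylate 8 (not isolated)
Conditions: LDA, THF, −78 °C; 5; then MsCl, Et3N, −78 °C to rt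
Reagents that add atoms: none
Why: A directed aldol addition of the preformed lithium enolate, followed by mesylation and E1cB elimination, replaces the hydroxide-mediated Claisen–Schmidt condensation, which would strip the aryl silyl ether, and the elimination gives the conjugated E-alkene for steric reasons.

**Step 4**
Reactants: 9 the (E)-chalcone
Product: 10 1-[2,4-bis(benzyloxy)phenyl]-3-[4-(tert-butyldimethylsilyloxy)phenyl]propan-1-one
Conditions: H2 (4 atm), RhCl(PPh3)3 (5 mol %), toluene–EtOH, 50 °C
Reagents that add atoms: none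
Why: Homogeneous hydrogenation with RhCl(PPh3)3 saturates the disubstituted enone alkene but does not hydrogenolyse aryl benzyl ethers or reduce the aryl ketone, both of which Pd/C would endanger at this stage.

**Step 5**
Reactants: 10 the dihydrochalcone (two molecules)
Product: 12 (2R,3S)-1,4-bis[2,4-bis(benzyloxy)phenyl]-2,3-bis[4-(tert-butyldimethylsilyloxy)benzyl]butane-1,4-dione (meso), via lithium enolate 11 (not isolated)
Conditions: LDA, THF, −78 °C; CuCl2, DMF, −78 °C to rt; crystallisation or chromatography
Reagents that add atoms: none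
Why: Oxidative enolate homocoupling: CuCl2 oxidises the lithium (Z)-enolate 11 by one electron and the α-keto radicals (or copper enolates) join at carbon to form the future C3–C4 bond and both stereocentres with no inherent bias, so the meso isomer is selected by crystallisation or chromatography and is recognised by its failure to split on a chiral stationary phase.

**Step 6**
Reactants: 12 the meso bis-silyl ether
Product: 13 (2R,3S)-1,4-bis[2,4-bis(benzyloxy)phenyl]-2,3-bis(4-hydroxybenzyl)butane-1,4-dione (meso)
Conditions: TBAF, AcOH, THF, 0 °C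
Reagents that add atoms: none
Why: Fluoride-driven desilylation of the aryl silyl ethers; the acetic acid buffer protonates the phenoxides at once and keeps the medium non-basic, so that the two epimerisable centres next to the ketones keep the meso relation and the benzyl ethers are untouched.

**Step 7**
Reactants: 13 the meso bis(4-hydroxybenzyl) diketone
Product: 16 [(2R,3R,4S,5S)-2,5-bis(4-hydroxyphenyl)oxolane-3,4-diyl]bis{[2,4-bis(benzyloxy)phenyl]methanone} (meso 2,3-trans-3,4-cis-4,5-trans), via bis(quinone methide) 14 (not isolated), via hydroxy quinone methide 15 (not isolated)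
Conditions: DDQ (2.05 equiv, in portions), 1,4-dioxane–H2O 9:1, 0 °C to rt, dark
Reagents that add atoms: water, O
Why: Proposed new method: DDQ removes two electrons and two protons from each ring B phenol (oxidation at the phenol, then loss of a benzylic proton) to give bis(quinone methide) 14, water adds 1,6 to one methide carbon (O1–C2) to give 15, and the new hydroxyl adds 1,6 to the other methide carbon (O1–C5), each addition being paid for by rearomatisation; the second oxidation may equally follow the first hydration without changing the outcome. The closest known reaction types are the DDQ dehydrogenation of 4-alkylphenols with capture of the methide by water or an alcohol, and the hydration of 8–8'-coupled bis(quinone methides) from propenylphenols and hydroxycinnamates to 7,7'-epoxylignans; not yet shown is their merger on phenols without ortho substituents in which each methide carbon adjoins an enolisable CH–C(=O)Ar unit. The oxolane closes 5-exo-trig, because O1 attacks C5 while the C5=C(ipso) bond that is given up lies outside the new ring. C3 and C4 are carried over from meso 13 (3,4-cis), C5 is set in the closure by an envelope transition state that keeps the quinoid ring anti to the C4 aroyl group, and C2, set in a less biased acyclic addition, can be corrected because p-hydroxybenzylic C–O bonds re-ionise under mild acid (the hydroquinone formed, or a trace of PPTS once the oxidant is spent), so that each aryl group ends trans to its neighbour as in the acid equilibration of 2,5-diaryloxolane lignans. Chemoselectivity comes from the substrate: ring A is fully benzylated and deactivated by its carbonyl, so only ring B is oxidised, the 2'-O-benzyl group blocks the competing six-membered chromanone closure, ring B has no activated position for an aryltetralin closure, and an oxygen-bearing benzylic carbon makes its phenol a poorer donor than a remaining 4-alkylphenol, which should hold back over-oxidation. The one selectivity that the substrate does not secure, capture by water against loss of H3 or H4 from the methide, is addressed by the high water content, the absence of base and the low temperature.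

**Step 8**
Reactants: 16 the tetrabenzyl oxolane
Product: 17 [(2R,3R,4S,5S)-2,5-bis(4-hydroxyphenyl)oxolane-3,4-diyl]bis[(2,4-dihydroxyphenyl)methanone] (CNP0237262.1)
Conditions: H2 (1 atm), 10% Pd/C, EtOAc–EtOH, rt, stopped after four equivalents of H2
Reagents that add atoms: none
Why: Catalytic hydrogenolysis cleaves the four ArO–CH2Ph bonds much faster than the hindered ring C2–O1 and C5–O1 bonds, a selectivity familiar from phenolic 2,5-diaryloxolane lignans, and the neutral medium leaves C3 and C4 unepimerised and the electron-rich aryl ketones unreduced if the uptake is stopped at four equivalents of H2.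

**Compound list**
1 | 2',4'-dihydroxyacetophenone | CC(=O)c1ccc(O)cc1O | starting material
2 | benzyl bromide | BrCc1ccccc1 | starting material
3 | 2',4'-bis(benzyloxy)acetophenone | CC(=O)c1ccc(OCc2ccccc2)cc1OCc1ccccc1 | intermediate
4 | 4-hydroxybenzaldehyde | O=Cc1ccc(O)cc1 | starting material
5 | 4-(tert-butyldimethylsilyloxy)benzaldehyde | O=Cc1ccc(O[Si](C)(C)C(C)(C)C)cc1 | intermediate
6 | lithium enolate of 3 (not isolated) | [Li+].[O-]C(=C)c1ccc(OCc2ccccc2)cc1OCc1ccccc1 | intermediate
7 | lithium aldolate from 6 and 5, racemic (not isolated) | [Li+].[O-]C(CC(=O)c1ccc(OCc2ccccc2)cc1OCc1ccccc1)c1ccc(O[Si](C)(C)C(C)(C)C)cc1 | intermediate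
8 | aldol mesylate, racemic (not isolated) | CS(=O)(=O)OC(CC(=O)c1ccc(OCc2ccccc2)cc1OCc1ccccc1)c1ccc(O[Si](C)(C)C(C)(C)C)cc1 | intermediate
9 | (E)-1-[2,4-bis(benzyloxy)phenyl]-3-[4-(tert-butyldimethylsilyloxy)phenyl]prop-2-en-1-one | O=C(/C=C/c1ccc(O[Si](C)(C)C(C)(C)C)cc1)c1ccc(OCc2ccccc2)cc1OCc1ccccc1 | intermediate
10 | 1-[2,4-bis(benzyloxy)phenyl]-3-[4-(tert-butyldimethylsilyloxy)phenyl]propan-1-one | O=C(CCc1ccc(O[Si](C)(C)C(C)(C)C)cc1)c1ccc(OCc2ccccc2)cc1OCc1ccccc1 | intermediate
11 | lithium (Z)-enolate of 10 (not isolated) | [Li+].[O-]/C(=C\Cc1ccc(O[Si](C)(C)C(C)(C)C)cc1)c1ccc(OCc2ccccc2)cc1OCc1ccccc1 | intermediate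
12 | meso-(2R,3S)-1,4-bis[2,4-bis(benzyloxy)phenyl]-2,3-bis[4-(tert-butyldimethylsilyloxy)benzyl]butane-1,4-dione | O=C(c1ccc(OCc2ccccc2)cc1OCc1ccccc1)[C@@H](Cc1ccc(O[Si](C)(C)C(C)(C)C)cc1)[C@@H](Cc1ccc(O[Si](C)(C)C(C)(C)C)cc1)C(=O)c1ccc(OCc2ccccc2)cc1OCc1ccccc1 | intermediate
13 | meso-(2R,3S)-1,4-bis[2,4-bis(benzyloxy)phenyl]-2,3-bis(4-hydroxybenzyl)butane-1,4-dione | O=C(c1ccc(OCc2ccccc2)cc1OCc1ccccc1)[C@@H](Cc1ccc(O)cc1)[C@@H](Cc1ccc(O)cc1)C(=O)c1ccc(OCc2ccccc2)cc1OCc1ccccc1 | intermediate
14 | meso-1,4-bis[2,4-bis(benzyloxy)phenyl]-2,3-bis[(4-oxocyclohexa-2,5-dien-1-ylidene)methyl]butane-1,4-dione (not isolated) | O=C(c1ccc(OCc2ccccc2)cc1OCc1ccccc1)[C@@H](C=C1C=CC(=O)C=C1)[C@@H](C=C1C=CC(=O)C=C1)C(=O)c1ccc(OCc2ccccc2)cc1OCc1ccccc1 | intermediate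
15 | 1,4-bis[2,4-bis(benzyloxy)phenyl]-2-[hydroxy(4-hydroxyphenyl)methyl]-3-[(4-oxocyclohexa-2,5-dien-1-ylidene)methyl]butane-1,4-dione, racemic, one enantiomer drawn (not isolated) | O=C(c1ccc(OCc2ccccc2)cc1OCc1ccccc1)[C@@H]([C@@H](O)c1ccc(O)cc1)[C@@H](C=C1C=CC(=O)C=C1)C(=O)c1ccc(OCc2ccccc2)cc1OCc1ccccc1 | intermediate
16 | [(2R,3R,4S,5S)-2,5-bis(4-hydroxyphenyl)oxolane-3,4-diyl]bis{[2,4-bis(benzyloxy)phenyl]methanone}, meso | O=C(c1ccc(OCc2ccccc2)cc1OCc1ccccc1)[C@@H]1[C@H](C(=O)c2ccc(OCc3ccccc3)cc2OCc2ccccc2)[C@@H](c2ccc(O)cc2)O[C@H]1c1ccc(O)cc1 | intermediate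
17 | [(2R,3R,4S,5S)-2,5-bis(4-hydroxyphenyl)oxolane-3,4-diyl]bis[(2,4-dihydroxyphenyl)methanone], meso | O=C(c1ccc(O)cc1O)[C@@H]1[C@H](C(=O)c2ccc(O)cc2O)[C@@H](c2ccc(O)cc2)O[C@H]1c1ccc(O)cc1 | target

Total step count: 8
Longest linear sequence: 7 (steps 1, 3, 4, 5, 6, 7, 8; the branch through step 2 is equally long)

**Steps most likely to fail**

1. Step 7 (the labelled step).
   - Risk: proton loss from C3 or C4 of a methide (tautomerisation) may outrun capture by water and erase the 3,4-cis relation.
   - Risk: the product may be dehydrogenated further at C2–H and C5–H, with aromatisation of the oxolane.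
   - Risk: the acyclic water addition may leave C2 uncorrected.
   - Fallback, using known reaction types only and no phenol oxidation: it sets out from lithium aldolate 7 and comes back at 16. The aldolate is quenched with AcOH at −78 °C to the free aldol F1. Its carbinol is silylated (TBSOTf, 2,6-lutidine) to the bis-silyl ether F2. Oxidative enolate homocoupling as in step 5 (LDA, then CuCl2) gives the tetrasilylated dimer F3, and HF·pyridine in THF frees the bis(benzylic alcohol) F4. PPTS in CH2Cl2 then closes the oxolane by cyclodehydration through a 4-hydroxybenzyl cation, the classical closure of 1,4-diaryl-1,4-diols to 2,5-diaryloxolanes. Both benzylic oxygen atoms then come from the aldehyde. The carbinol configurations need no control because these centres ionise, and the 3,4-cis series is separated from the 3,4-trans series at the stage of 16.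

2. Step 5.
   - Risk: there may be no preference for the meso diastereomer.
   - Risk: CuCl2 may chlorinate the enolate or dehydrogenate it back to the enone.
   - Fallback: it sets out from 9 and comes back at 12, bypassing 10 and the lithium enolate. RhCl(PPh3)3-catalysed 1,4-hydrosilylation of 9 with Et3SiH gives the triethylsilyl enol ether F5. This is coupled with Ag2O in DMSO (oxidative homocoupling of silyl enol ethers, with no strong base and no chloride source). The racemic diastereomer F6 that is separated from 12 is stirred with anhydrous DBU in toluene, which re-establishes the equilibrium between the two diastereomers by enolisation, and is recycled.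

3. Step 8.
   - Risk: the ring C2–O1 and C5–O1 bonds, both benzylic, may be hydrogenolysed before the fourth benzyl ether has gone.
   - Risk: the aryl ketones may be partly reduced in the same interval.
   - Fallback: the benzyl groups are removed before the sensitive ring exists. It sets out from 12 and comes back at 17. Hydrogenolysis of 12 (H2, Pd/C, EtOAc) gives the ring A tetraphenol F7, and Ac2O–pyridine gives the tetraacetate F8. HF·pyridine frees ring B to give the diphenol tetraacetate F9, and the conditions of step 7 give the oxolane tetraacetate F10. The aryl acetates are then taken off under neutral conditions (NH4OAc, aqueous MeOH, rt) to give 17.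

**Further compounds**
F1 | step 7 | 1-[2,4-bis(benzyloxy)phenyl]-3-[4-(tert-butyldimethylsilyloxy)phenyl]-3-hydroxypropan-1-one, racemic | O=C(CC(O)c1ccc(O[Si](C)(C)C(C)(C)C)cc1)c1ccc(OCc2ccccc2)cc1OCc1ccccc1
F2 | step 7 | 1-[2,4-bis(benzyloxy)phenyl]-3-(tert-butyldimethylsilyloxy)-3-[4-(tert-butyldimethylsilyloxy)phenyl]propan-1-one, racemic | O=C(CC(O[Si](C)(C)C(C)(C)C)c1ccc(O[Si](C)(C)C(C)(C)C)cc1)c1ccc(OCc2ccccc2)cc1OCc1ccccc1
F3 | step 7 | 1,4-bis[2,4-bis(benzyloxy)phenyl]-2,3-bis{(tert-butyldimethylsilyloxy)[4-(tert-butyldimethylsilyloxy)phenyl]methyl}butane-1,4-dione, drawn with the C2–C3 relation that leads to 16, carbinol centres as a mixture | O=C(c1ccc(OCc2ccccc2)cc1OCc1ccccc1)[C@@H](C(O[Si](C)(C)C(C)(C)C)c1ccc(O[Si](C)(C)C(C)(C)C)cc1)[C@@H](C(O[Si](C)(C)C(C)(C)C)c1ccc(O[Si](C)(C)C(C)(C)C)cc1)C(=O)c1ccc(OCc2ccccc2)cc1OCc1ccccc1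
F4 | step 7 | 1,4-bis[2,4-bis(benzyloxy)phenyl]-2,3-bis[hydroxy(4-hydroxyphenyl)methyl]butane-1,4-dione, same C2–C3 relation, carbinol centres as a mixture | O=C(c1ccc(OCc2ccccc2)cc1OCc1ccccc1)[C@@H](C(O)c1ccc(O)cc1)[C@@H](C(O)c1ccc(O)cc1)C(=O)c1ccc(OCc2ccccc2)cc1OCc1ccccc1
F5 | step 5 | (Z)-triethylsilyl enol ether of 10 | CC[Si](CC)(CC)O/C(=C\Cc1ccc(O[Si](C)(C)C(C)(C)C)cc1)c1ccc(OCc2ccccc2)cc1OCc1ccccc1
F6 | step 5 | rac-(2S,3S)-1,4-bis[2,4-bis(benzyloxy)phenyl]-2,3-bis[4-(tert-butyldimethylsilyloxy)benzyl]butane-1,4-dione, one enantiomer drawn | O=C(c1ccc(OCc2ccccc2)cc1OCc1ccccc1)[C@@H](Cc1ccc(O[Si](C)(C)C(C)(C)C)cc1)[C@H](Cc1ccc(O[Si](C)(C)C(C)(C)C)cc1)C(=O)c1ccc(OCc2ccccc2)cc1OCc1ccccc1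
F7 | step 8 | meso-1,4-bis(2,4-dihydroxyphenyl)-2,3-bis[4-(tert-butyldimethylsilyloxy)benzyl]butane-1,4-dione | O=C(c1ccc(O)cc1O)[C@@H](Cc1ccc(O[Si](C)(C)C(C)(C)C)cc1)[C@@H](Cc1ccc(O[Si](C)(C)C(C)(C)C)cc1)C(=O)c1ccc(O)cc1O
F8 | step 8 | meso-1,4-bis(2,4-diacetoxyphenyl)-2,3-bis[4-(tert-butyldimethylsilyloxy)benzyl]butane-1,4-dione | O=C(c1ccc(OC(C)=O)cc1OC(C)=O)[C@@H](Cc1ccc(O[Si](C)(C)C(C)(C)C)cc1)[C@@H](Cc1ccc(O[Si](C)(C)C(C)(C)C)cc1)C(=O)c1ccc(OC(C)=O)cc1OC(C)=O
F9 | step 8 | meso-1,4-bis(2,4-diacetoxyphenyl)-2,3-bis(4-hydroxybenzyl)butane-1,4-dione | O=C(c1ccc(OC(C)=O)cc1OC(C)=O)[C@@H](Cc1ccc(O)cc1)[C@@H](Cc1ccc(O)cc1)C(=O)c1ccc(OC(C)=O)cc1OC(C)=O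
F10 | step 8 | [(2R,3R,4S,5S)-2,5-bis(4-hydroxyphenyl)oxolane-3,4-diyl]bis[(2,4-diacetoxyphenyl)methanone], meso | O=C(c1ccc(OC(C)=O)cc1OC(C)=O)[C@@H]1[C@H](C(=O)c2ccc(OC(C)=O)cc2OC(C)=O)[C@@H](c2ccc(O)cc2)O[C@H]1c1ccc(O)cc1
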